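**Assumptions (one line):** 2-methylcyclohexane-1,3-dione and 3-methoxybenzoic acid are bought. The bridged keto-acid 15 is made racemic, and the A-ring lactone 10 fixes the absolute configuration when the two are joined as diastereomeric esters.

## Retrosynthetic overview
1. Ludongnin A comes from the C15 enone (SeO2, then MnO2) on the C11 alcohol. That alcohol comes from thermodynamic reduction of a C11 ketone carried through the synthesis alongside the exocyclic methylene.
2. The pentacycle comes from a tethered intramolecular Mukaiyama–Michael (C9–C10 bond). It joins the bridged keto-acid 15 to the A-ring unsaturated lactone 10 and closes the 7,20-δ-lactone.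
3. Keto-acid 15 comes from a vinyl-radical 5-exo closure onto cyclohexenone 14. Enone 14 comes from Birch reductive alkylation (dearomatisation) of 3-methoxybenzoic acid, which builds the quaternary C8.
4. Lactone 10 (with the 6,19-γ-lactone) comes from Ru-catalysed desymmetrisation of the prochiral dione 3, which sets C4. C10 is then functionalised and the unsaturated lactone formed by enol-triflate carbonylation.
5. Ring order: A ring and 6,19-lactone (in 10) → C ring (Birch) → D ring (radical) → 7,20-lactone with C9–C10, C5 (Michael).

## Route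

**Step 1**
Reactants: 1 (2-methylcyclohexane-1,3-dione), 2 (benzyl chloromethyl ether)
Product: 3 (2-[(benzyloxy)methyl]-2-methylcyclohexane-1,3-dione)
Conditions: NaH, THF/DMPU, 0 °C → rt
Reagents that add atoms: none
Why: C-alkylation of the dione enolate gives a Cs-symmetric, prochiral 2,2-disubstituted dione whose two carbonyls are enantiotopic.

**Step 2**
Reactants: 3
Product: 4 ((2R,3S)-2-[(benzyloxy)methyl]-3-hydroxy-2-methylcyclohexan-1-one)
Conditions: RuCl[(S,S)-TsDPEN](p-cymene) (1 mol %, enantiomer chosen to give 2R), HCO2H/Et3N 5:2, CH2Cl2, 30 °C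
Reagents that add atoms: none (formate supplies H only)
Why: Noyori asymmetric transfer hydrogenation reduces one of the two enantiotopic carbonyls, which sets the C4 quaternary centre (enantio-determining step). The carbinol centre is removed in step 4, so its configuration is irrelevant.

**Step 3**
Reactants: 4
Product: 5 (O-[(1S,2R)-2-[(benzyloxy)methyl]-2-methyl-3-oxocyclohexyl] O-phenyl carbonothioate)
Conditions: PhOC(S)Cl, DMAP, pyridine, MeCN, 0 °C → rt
Reagents that add atoms: phenyl chlorothionoformate, S=C(Cl)Oc1ccccc1
Why: Thionocarbonate formation prepares a Barton–McCombie deoxygenation; no stereocentre is touched.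

**Step 4**
Reactants: 5
Product: 6 ((2S)-2-[(benzyloxy)methyl]-2-methylcyclohexan-1-one)
Conditions: Bu3SnH, AIBN, PhMe, 110 °C
Reagents that add atoms: none (H only)
Why: Barton–McCombie radical deoxygenation removes the unwanted C3 oxygen; the quaternary C4 is unchanged.

**Step 5**
Reactants: 6, 2
Product: 7 ((2S)-2,6-bis[(benzyloxy)methyl]-2-methylcyclohexan-1-one, C6 epimer mixture)
Conditions: LDA, THF, −78 °C; then 2, −78 °C → rt
Reagents that add atoms: none (2 is the electrophile)
Why: The quaternary C4 blocks one α-side, so kinetic enolate alkylation occurs only at C10 (the future C20 carbon). The new C10 centre is destroyed in step 7.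

**Step 6**
Reactants: 7
Product: 8 ((6S)-2,6-bis[(benzyloxy)methyl]-6-methylcyclohex-1-en-1-yl triflate)
Conditions: KHMDS, THF, −78 °C; then PhNTf2
Reagents that add atoms: N-phenyl-bis(trifluoromethanesulfonimide), O=S(=O)(C(F)(F)F)N(c1ccccc1)S(=O)(=O)C(F)(F)F
Why: Only one enolisable side remains, so the tetrasubstituted enol triflate forms regiospecifically.

**Step 7**
Reactants: 8
Product: 9 (methyl (6R)-2,6-bis[(benzyloxy)methyl]-6-methylcyclohex-1-ene-1-carboxylate)
Conditions: Pd(OAc)2, PPh3, CO (1 atm), Et3N, MeOH/DMF, 65 °C
Reagents that add atoms: carbon monoxide, [C-]#[O+]; methanol, CO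
Why: Pd-catalysed methoxycarbonylation of the enol triflate installs C6 and the C5=C10 enoate; C10 becomes sp2, so its stereochemistry is erased. The descriptor changes from S to R only because the CIP priorities change, not the geometry.

**Step 8**
Reactants: 9
Product: 10 ((3aR)-7-(hydroxymethyl)-3a-methyl-3a,4,5,6-tetrahydro-2-benzofuran-1(3H)-one)
Conditions: H2 (1 atm), Pd(OH)2/C, MeOH; then TsOH, PhMe, 70 °C
Reagents that add atoms: none
Why: Hydrogenolysis removes both benzyl ethers. The freed C19-OH closes the 5-membered 6,19-lactone onto the C6 ester, and the hindered tetrasubstituted enoate survives. The free C20 allylic alcohol is kept for tethering.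

**Step 9**
Reactants: 11 (3-methoxybenzoic acid), 12 (2,3-dibromopropene)
Product: 13 (1-(2-bromoallyl)-3-methoxycyclohexa-2,5-diene-1-carboxylic acid, racemic)
Conditions: Li, NH3(l), THF, tBuOH (1 equiv), −78 °C; isoprene quench; then 12, −78 → −33 °C
Reagents that add atoms: none
Why: Birch reductive alkylation dearomatises the ring and builds the quaternary C8 carrying the C15–C16 vinyl bromide. The benzoate dianion is alkylated at the ipso carbon.

**Step 10**
Reactants: 13
Product: 14 (1-(2-bromoprop-2-en-1-yl)-3-oxocyclohex-4-ene-1-carboxylic acid, racemic)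
Conditions: 3 M HCl, THF, 50 °C
Reagents that add atoms: water, O
Why: Enol-ether hydrolysis gives the β,γ-enone, which isomerises under acid to the conjugated 5,5-disubstituted cyclohex-2-enone, placing C11 (ketone), C12=C13 and C9 (α′-CH2) correctly.

**Step 11**
Reactants: 14
Product: 15 ((1R,5S)-6-methylidene-3-oxobicyclo[3.2.1]octane-1-carboxylic acid; formed racemic, enantiomer shown)
Conditions: Bu3SnH (syringe pump), AIBN, PhH, 80 °C, 0.01 M
Reagents that add atoms: none (H replaces Br)
Why: The vinyl radical at C16 undergoes 5-exo-trig addition to the enone β-carbon C13, closing the D ring. Bridging fixes C13 relative to C8, and the exocyclic C16=C17 methylene is retained; the α-keto radical at C12 is reduced by tin hydride.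

**Step 12**
Reactants: 15, 10
Product: 16 ([(3aR)-3a-methyl-1-oxo-1,3,3a,4,5,6-hexahydro-2-benzofuran-7-yl]methyl (1R,5S)-6-methylidene-3-oxobicyclo[3.2.1]octane-1-carboxylate)
Conditions: 2,4,6-Cl3C6H2COCl, Et3N, THF; then 10, DMAP, PhMe, 50 °C; separate diastereomers by chromatography
Reagents that add atoms: none (the acyl chloride is lost as byproduct)
Why: Yamaguchi esterification forms the C7–O–C20 tether. The racemic acid and enantiopure alcohol give two diastereomeric esters, and the one shown is carried forward, so C4 of 10 defines the absolute configuration.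

**Step 13**
Reactants: 16
Product: 17 (11-oxo-6,7-seco-ent-kaur-16-ene 6,19:7,20-bis-lactone)
Conditions: TMSOTf, Et3N, CH2Cl2, 0 °C; then TMSNTf2 (10 mol %), −78 → 0 °C; aq. NH4Cl
Reagents that add atoms: none (silyl groups leave on work-up)
Why: Proposed new method: the C9 silyl enol ether adds to the Lewis-acid-activated β-carbon (C10) of the tetrasubstituted unsaturated lactone through a six-membered tethered transition state (6-exo-trig, ester in the E conformation), closing the δ-lactone and the vicinal quaternary C10 / tertiary C9 centres. The tether delivers the enol ether on the exo face of the bicycle, giving the cis-fused lactone. C5 is protonated on work-up to the cis-fused 6,19-lactone, and C9 is epimerisable α to the ketone. The closest known reaction is the intramolecular Mukaiyama–Michael addition of silyl enol ethers to β,β-disubstituted enoates.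

**Step 14**
Reactants: 17
Product: 18 (11-hydroxy analogue of 17, C15 still CH2)
Conditions: Al(OiPr)3, iPrOH/PhMe, 80 °C
Reagents that add atoms: none (H from iPrOH)
Why: The C11 ketone flanks the syn-axial 2-carbon bridge, so kinetic hydride addition would give the axial alcohol. Meerwein–Ponndorf–Verley equilibration instead gives the more stable equatorial (exo) 11-OH shown in the target.

**Step 15**
Reactants: 18
Product: 19 (15-hydroxy derivative of 18, C15 epimers)
Conditions: SeO2, TBHP, CH2Cl2, rt
Reagents that add atoms: selenium dioxide, O=[Se]=O; tert-butyl hydroperoxide, CC(C)(C)OO (oxygen source)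
Why: SeO2 ene/[2,3] allylic hydroxylation at C15, the only allylic CH2 (the C13 bridgehead cannot react, by Bredt's rule). The new stereocentre is removed in the next step.

**Step 16**
Reactants: 19
Product: 20 (ludongnin A)
Conditions: MnO2, CH2Cl2, rt
Reagents that add atoms: none
Why: MnO2 oxidises the allylic C15 alcohol selectively, leaving the saturated C11 alcohol untouched, to give the exocyclic-methylene enone.

## Compound list
1 | 2-methylcyclohexane-1,3-dione | CC1C(=O)CCCC1=O | starting material
2 | benzyl chloromethyl ether | ClCOCc1ccccc1 | starting material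
3 | 2-[(benzyloxy)methyl]-2-methylcyclohexane-1,3-dione | CC1(COCc2ccccc2)C(=O)CCCC1=O | intermediate
4 | (2R,3S)-2-[(benzyloxy)methyl]-3-hydroxy-2-methylcyclohexan-1-one | O=C1CCC[C@H](O)[C@@]1(C)COCc1ccccc1 | intermediate
5 | O-[(1S,2R)-2-[(benzyloxy)methyl]-2-methyl-3-oxocyclohexyl] O-phenyl carbonothioate | O=C1CCC[C@H](OC(=S)Oc2ccccc2)[C@@]1(C)COCc1ccccc1 | intermediate
6 | (2S)-2-[(benzyloxy)methyl]-2-methylcyclohexan-1-one | O=C1CCCC[C@@]1(C)COCc1ccccc1 | intermediate
7 | (2S)-2,6-bis[(benzyloxy)methyl]-2-methylcyclohexan-1-one (C6 epimer mixture) | O=C1C(COCc2ccccc2)CCC[C@@]1(C)COCc1ccccc1 | intermediate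
8 | (6S)-2,6-bis[(benzyloxy)methyl]-6-methylcyclohex-1-en-1-yl trifluoromethanesulfonate | FC(F)(F)S(=O)(=O)OC1=C(COCc2ccccc2)CCC[C@@]1(C)COCc1ccccc1 | intermediate
9 | methyl (6R)-2,6-bis[(benzyloxy)methyl]-6-methylcyclohex-1-ene-1-carboxylate | COC(=O)C1=C(COCc2ccccc2)CCC[C@@]1(C)COCc1ccccc1 | intermediate
10 | (3aR)-7-(hydroxymethyl)-3a-methyl-3a,4,5,6-tetrahydro-2-benzofuran-1(3H)-one | OCC1=C2C(=O)OC[C@]2(C)CCC1 | intermediate
11 | 3-methoxybenzoic acid | COc1cccc(C(=O)O)c1 | starting material
12 | 2,3-dibromopropene | C=C(Br)CBr | starting material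
13 | 1-(2-bromoallyl)-3-methoxycyclohexa-2,5-diene-1-carboxylic acid (racemic) | COC1=CC(CC(Br)=C)(C(=O)O)C=CC1 | intermediate
14 | 1-(2-bromoprop-2-en-1-yl)-3-oxocyclohex-4-ene-1-carboxylic acid (racemic) | O=C1C=CCC(CC(Br)=C)(C(=O)O)C1 | intermediate
15 | (1R,5S)-6-methylidene-3-oxobicyclo[3.2.1]octane-1-carboxylic acid (racemic; enantiomer shown) | OC(=O)[C@]12CC(=O)C[C@H](C1)C(=C)C2 | intermediate
16 | ester of 15 with 10 (diastereomer carried forward) | O=C(OCC1=C2C(=O)OC[C@]2(C)CCC1)[C@]12CC(=O)C[C@H](C1)C(=C)C2 | intermediate
17 | 11-oxo-6,7-seco-ent-kaur-16-ene 6,19:7,20-bis-lactone | C=C1C[C@]23C[C@H]1CC(=O)[C@H]2[C@@]1(CCC[C@@]2(C)COC(=O)[C@H]21)COC3=O | intermediate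
18 | 11-hydroxy-6,7-seco-ent-kaur-16-ene 6,19:7,20-bis-lactone | C=C1C[C@]23C[C@H]1C[C@@H](O)[C@H]2[C@@]1(CCC[C@@]2(C)COC(=O)[C@H]21)COC3=O | intermediate
19 | 11,15-dihydroxy analogue of 18 (C15 epimers) | C=C1C(O)[C@]23C[C@H]1C[C@@H](O)[C@H]2[C@@]1(CCC[C@@]2(C)COC(=O)[C@H]21)COC3=O | intermediate
20 | ludongnin A | C=C1C(=O)[C@]23C[C@H]1C[C@@H](O)[C@H]2[C@@]1(CCC[C@@]2(C)COC(=O)[C@H]21)COC3=O | target

**Total steps:** 16. **Longest linear sequence:** 13 (steps 1–8, 12–16).

**Three steps most likely to fail:**
1. **Step 13 (Mukaiyama–Michael).** The acceptor is a tetrasubstituted enoate, the ring closure forms vicinal quaternary and tertiary centres, and the C10 configuration is uncertain. Fallback (changes the approach): esterify acid 13 (not 15) with the tertiary β-bromo lactone made by adding HBr to 10, run a Pd-catalysed radical (Heck-type) 6-exo closure onto the Birch enol ether, then apply steps 10–11.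
2. **Step 7 (carbonylation of the hindered tetrasubstituted enol triflate).** Fallback (changes the approach): convert ketone 7 to the C5 nitrile with TosMIC, remove the benzyl groups and lactonise, then dehydrogenate the lactone (LDA/PhSeCl, then H2O2) to give 10.
3. **Step 14 (C11 stereochemistry).** The equilibrium may not favour the equatorial alcohol. Fallback (changes the approach): reduce kinetically with NaBH4 to the axial alcohol, invert it by Mitsunobu with p-nitrobenzoic acid, and cleave the ester enzymatically.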